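Amounts first: the runs told me what G had become, never what J had paid, so I kept a ledger in fractions of the G charged.

| flask | G | J | remark | time |
|---|---|---|---|---|
| south-west | 1.1 M | 0.70 equiv | run made earlier |  |
| midnight | 1.7 M | 1.40 equiv |  | 25 h |
| dusk | 1.7 M | 0.700 equiv |  | 25 h |

south-west run (percent of the G charged)

| time / h | E / % | Z / % | D / % | G / % |
|---|---|---|---|---|
| 0.500 | 0 | 1 | 2 | 98 |
| 1.33 | 0 | 0 | 6 | 96 |
| 2.50 | 4 | 5 | 12 | 81 |
| 4.00 | 5 | 10 | 15 | 75 |
| 5.00 | 11 | 4 | 19 | 70 |
| 8.00 | 6 | 11 | 19 | 61 |

(scatter of a reading: 2 percentage points)

- J is a solid; its amount is given per volume of the solution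
- the earlier runs were read with a standard deviation of 2 percentage points
- at the start none of J is in solution

- which of these there is most of at the end, counted by the G in it, midnight (G / Z / E / D)
- which of these there is most of at the end, counted by the G in it, dusk (G / Z / E / D)
- amount of the one of these that there is most of at the end, in percent of the G charged, midnight
- amount of the one of these that there is most of at the end, in percent of the G charged, dusk

I set the zero of the scale at the plain case, one J for each G consumed, and booked a second J for each G ending in Z; that second J was my guess, since no reading shows it. Over the south-west readings from 4.00 h on, Z held 25.0% of the product counted and D held 53.0%. So the price of G came to 1.25: the J spent per G consumed, which is one plus the share of Z.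

In dusk, the charge of 0.700 equiv bought 0.560 of the G, less than the G charged, so J was the limiting reagent and the books closed with G at 44.0%. In midnight, 1.40 equiv bought 1.12, more than the G charged, so time kept those books. I carried the south-west pace, G at 61% after 8.00 h, over 25 h, which left G at 21.3%. The rest, at D's share, gave D 41.7%, more than G or Z.

The forecast said Z at 34% for midnight and G at 48% for dusk, on the ground that “That leaves G stranded at about 50%”. The flasks gave D at 46.2% in midnight and G at 44.7% in dusk.

    G + L → D (k = 0.120 L mol⁻¹ h⁻¹)
    G + 2 L → Z (k = 0.0880 L² mol⁻² h⁻¹)
    J ⇌ L, rate k3*(cs3 - [L]) while solid is left; crystals form when [L] > cs3 (solubility = 0.790 M, k = 1.00 h⁻¹)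
    D ⇌ E (K = 0.370, k = 0.520 h⁻¹)

At 1.23 h in dusk, G went to D 2.8 times as fast as to Z, the faster branch. That ratio makes the price 1.26, against my 1.25. The neighbour flask, dusk with 1.20 equiv of J, ended with G at 16.4% and Z at 23.8%, a price of 1.28. Its books therefore show 0.126 of J unspent, and dissolved L stood at 0.126 of the G charged.

The runs were computed on assumed constants.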